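A small charge of Q, 0.018 M, meets 0.0450 M of G, and I take the two to react one to one. So I carry one quantity, the surplus 0.0270 M: charged G minus charged Q, the reagent still standing when the last Q goes. It is positive here, so Q is the limiting reagent.

| flask | Q | G | remark | time | volume of the second phase over the first |
|---|---|---|---|---|---|
| dusk | 0.027 M | 0.045 M | run made earlier |  |  |
| flask | 0.018 M | 0.0450 M |  | 1.0 h | 1.0 |

dusk run (percent of the Q charged): time / min: D / % = 0.333: 5.2; 1.00: 24.9; 1.50: 39.0; 2.50: 57.9; 4.00: 73.2; 5.00: 80.2; 6.00: 84.4

(scatter of a reading: 0.3 percentage points)

1. the best time, 1.0 h at the latest, for D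
2. the amount of D, in percent of the Q charged, at that time
3. earliest time at which at least nineteen twentieths of that best amount are there
4. latest time at which they still are

- in the second phase: G; everything else is in the first
- charges count per volume of the first phase; a concentration in a rate is the amount of a species over the volume of its own phase; every rate counts per litre of the first phase
- the earlier runs hold the two phases in the same ratio of volumes as the flask asked about

I follow the Q left, not the D made, and the tail of the dusk run gives its fall:

| Time | Q left | G charged minus D made |
|---|---|---|
| 4.00 min | 26.8% | 0.0252 M |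
| 5.00 min | 19.8% | 0.0233 M |
| 6.00 min | 15.6% | 0.0222 M |

The logarithm of Q left drops by 0.271 /min, so with the middle G of the table the drop per unit of G, κ, reads 11.6 /M/min.

For the flask I take G at the surplus for the last of the Q, so by my reckoning Q left falls at 0.313 /min and halves every 2.22 min. The dusk run starts slowly, with 5.2% at 0.333 min, then climbs at 0.295 /min of its charge. I draw that start for the flask, which has the same G. The slope lies close to my tail rate, so I expect no sharp knee. By my reckoning 5% of Q is left at 0.160 h, and D runs towards 100%; the dusk readings stop at 84.4%, still rising.

The forecast gives 100% at 1 h, opening at 0.143 h, earlier than my time, and shutting at 1 h. It warns that “one short run can't rule out a small decay over an hour”.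

The flask gives 94.1% at 0.189 h, opening at 0.104 h and shutting at 0.419 h.

    X ⇌ G, rate k1*([X] - [G]/K1) per volume of the first phase (partition coefficient = 1.10, kL = 1.10 /min)
    Q + X → D (k = 29.0 /M/min)
    Q → E (k = 5.50 × 10⁻⁵ /min)
    X → J (k = 0.00580 /min)
    X + D → L (k = 0.410 /M/min)

In the flask the surplus of 0.0270 M does not sit idle: Q stands at 0% at 1.00 h, yet X, the reagent in the reaction phase, stands at 0.00908 M and D has dropped to 77.4%. Without the path from X + D to L, the highest D of the flask goes from 94.1% to >99.9%. The neighbour flask with 0.072 M of Q has a surplus of −0.0270 M, so G is limiting there, and 37.5% of its Q has no partner; it ends with 38% of Q left, X at 5.98 × 10⁻¹¹ M and L at 0.483%.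

The readings were computed on assumed constants; the scatter is artificial.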